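**Assumption:** the target SMILES has no stereocentre (it is drawn as the achiral 2‑hydroxyindole tautomer of a 3‑substituted oxindole, whose C3–H form racemises freely), so "single enantiomer" has no consequence and no stereocentre needs to be set.

## Retrosynthetic overview

1. Target ⇐ one global hydrogenolysis of a benzyl ether / benzyl ester precursor (9).
2. Oxindole ⇐ acid hydrolysis of a 2‑chloroindole carried as a latent oxindole from commercial 2‑chloroindole‑3‑carbaldehyde.
3. Pyrrole ⇐ denitrative oxidative aromatisation of a 4‑nitroprolinate. No cross‑coupling on a halopyrrole is used.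
4. 4‑Nitroprolinate ⇐ Ag(I) azomethine‑ylide [3+2] (key step): the glycinate imine of 5‑benzyloxyindole‑3‑carbaldehyde supplies C5–N–C2, and 2‑chloro‑3‑(2‑nitrovinyl)indole supplies C3–C4.
5. Ring order: both indole rings are bought; the only ring built is the pyrrole (pyrrolidine in step 3, aromatised in step 4); the oxindole is unmasked in step 5.

## Route

**Step 1**
Reactants: 1, 2‑chloro‑1H‑indole‑3‑carbaldehyde; 2, nitromethane
Product: 3, (E)‑2‑chloro‑3‑(2‑nitrovinyl)‑1H‑indole
Conditions: NH4OAc (0.5 equiv), MeNO2 (solvent), 90 °C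
Reagents that add atoms: nitromethane, C[N+](=O)[O-] (reactant 2)
Why: Henry (nitroaldol) condensation–dehydration gives the conjugated (E)‑nitroalkene under thermodynamic control, and the N–H 2‑chloroindole is a poor SNAr substrate under these conditions, so the chlorine is retained.

**Step 2**
Reactants: 4, 5‑(benzyloxy)‑1H‑indole‑3‑carbaldehyde; 5, glycine benzyl ester hydrochloride
Product: 6, benzyl (E)‑N‑{[5‑(benzyloxy)‑1H‑indol‑3‑yl]methylidene}glycinate
Conditions: Et3N (1.1 equiv), MgSO4, CH2Cl2, rt to 40 °C; used crude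
Reagents that add atoms: none beyond the two reactants
Why: Schiff‑base condensation driven by the drying agent gives the E‑aldimine, whose imine N and ester C=O are set up to chelate Ag(I) in the next step.

**Step 3 (key step)**
Reactants: 6, glycinate imine; 3, nitroalkene
Product: 7, benzyl 5‑[5‑(benzyloxy)‑1H‑indol‑3‑yl]‑3‑(2‑chloro‑1H‑indol‑3‑yl)‑4‑nitropyrrolidine‑2‑carboxylate (racemic; major endo isomer 2,4,5‑cis / 3,4‑trans, with some exo isomer)
Conditions: AgOAc (10 mol %), Et3N (20 mol %), THF, rt
Reagents that add atoms: none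
Why: Ag(I)‑catalysed 1,3‑dipolar cycloaddition of an N‑metalated azomethine ylide (stepwise Michael–Mannich), in which the glycinate α‑carbon attacks the nitroalkene carbon bearing the chloroindole and the nitronate closes onto the imine carbon; this fixes the 2‑ester / 3‑chloroindolyl / 4‑nitro / 5‑benzyloxyindolyl pattern, and the four new stereocentres are all erased in step 4, so their configuration is irrelevant.

**Step 4**
Reactants: 7, 4‑nitroprolinate
Product: 8, benzyl 5‑[5‑(benzyloxy)‑1H‑indol‑3‑yl]‑3‑(2‑chloro‑1H‑indol‑3‑yl)‑1H‑pyrrole‑2‑carboxylate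
Conditions: activated MnO2 (5 equiv), THF, 50 °C; then DBU (2 equiv), 50 °C
Reagents that add atoms: none (net loss of H2 and HNO2)
Why: Oxidative denitrative aromatisation of a 4‑nitroprolinate, in which MnO2 dehydrogenates the amine to the cyclic imine, DBU equilibrates the imine tautomers and expels nitrite by E1cB from the α‑imino ester (the same HNO2 loss that ends a Barton–Zard pyrrole synthesis), and the resulting 2H‑pyrrole tautomerises to the aromatic pyrrole with C4–H.

**Step 5**
Reactants: 8, chloroindolyl pyrrole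
Product: 9, benzyl 5‑[5‑(benzyloxy)‑1H‑indol‑3‑yl]‑3‑(2‑oxoindolin‑3‑yl)‑1H‑pyrrole‑2‑carboxylate (= 2‑hydroxy‑1H‑indol‑3‑yl tautomer; oxindole C3–H racemic and labile)
Conditions: AcOH–2 M aq HCl (3:1), 70 °C, Ar
Reagents that add atoms: water, O
Why: Classical acid hydrolysis of a 2‑haloindole, in which C3‑protonation gives a 2‑chloro‑3H‑indolium ion that adds water and loses HCl, placing the oxindole oxygen only on the intended indole; the benzyl ether, benzyl ester and ester‑deactivated pyrrole should tolerate dilute acid, and argon prevents autoxidation of the 3‑aryl‑oxindole C–H.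

**Step 6**
Reactants: 9, dibenzyl‑protected precursor
Product: 10, violaceinic acid, 3‑(2‑hydroxy‑1H‑indol‑3‑yl)‑5‑(5‑hydroxy‑1H‑indol‑3‑yl)‑1H‑pyrrole‑2‑carboxylic acid
Conditions: H2 (1 atm), 10 % Pd/C, degassed THF–MeOH (1:1), rt; filter and concentrate under Ar
Reagents that add atoms: none (hydrogen only)
Why: Pd‑catalysed hydrogenolysis cleaves the aryl benzyl ether and the benzyl ester under neutral, oxygen‑free conditions (no chlorine is left to interfere) and leaves the indole, pyrrole and oxindole rings untouched at 1 atm; the product is prone to air‑driven oxidative decarboxylation, so it is handled under argon and stored cold.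

## Compound list

1 | 2‑chloro‑1H‑indole‑3‑carbaldehyde | O=Cc1c(Cl)[nH]c2ccccc12 | starting material
2 | nitromethane | C[N+](=O)[O-] | starting material
3 | (E)‑2‑chloro‑3‑(2‑nitrovinyl)‑1H‑indole | O=[N+]([O-])/C=C/c1c(Cl)[nH]c2ccccc12 | intermediate
4 | 5‑(benzyloxy)‑1H‑indole‑3‑carbaldehyde | O=Cc1c[nH]c2ccc(OCc3ccccc3)cc12 | starting material
5 | glycine benzyl ester hydrochloride | NCC(=O)OCc1ccccc1.Cl | starting material
6 | benzyl (E)‑N‑{[5‑(benzyloxy)‑1H‑indol‑3‑yl]methylidene}glycinate | O=C(C/N=C/c1c[nH]c2ccc(OCc3ccccc3)cc12)OCc1ccccc1 | intermediate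
7 | benzyl 5‑[5‑(benzyloxy)‑1H‑indol‑3‑yl]‑3‑(2‑chloro‑1H‑indol‑3‑yl)‑4‑nitropyrrolidine‑2‑carboxylate (racemic, major endo isomer drawn; all stereocentres removed in step 4) | O=C(OCc1ccccc1)[C@H]1N[C@@H](c2c[nH]c3ccc(OCc4ccccc4)cc23)[C@@H]([N+](=O)[O-])[C@@H]1c1c(Cl)[nH]c2ccccc12 | intermediate
8 | benzyl 5‑[5‑(benzyloxy)‑1H‑indol‑3‑yl]‑3‑(2‑chloro‑1H‑indol‑3‑yl)‑1H‑pyrrole‑2‑carboxylate | O=C(OCc1ccccc1)c1[nH]c(-c2c[nH]c3ccc(OCc4ccccc4)cc23)cc1-c1c(Cl)[nH]c2ccccc12 | intermediate
9 | benzyl 5‑[5‑(benzyloxy)‑1H‑indol‑3‑yl]‑3‑(2‑hydroxy‑1H‑indol‑3‑yl)‑1H‑pyrrole‑2‑carboxylate (oxindole tautomer racemic, labile) | O=C(OCc1ccccc1)c1[nH]c(-c2c[nH]c3ccc(OCc4ccccc4)cc23)cc1-c1c(O)[nH]c2ccccc12 | intermediate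
10 | violaceinic acid | O=C(O)c1[nH]c(-c2c[nH]c3ccc(O)cc23)cc1-c1c(O)[nH]c2ccccc12 | target

## Summary

Total steps: 6. Longest linear sequence: 5 (steps 2→3→4→5→6 from aldehyde 4; step 1 is the convergent branch).

Steps most likely to fail, each with a fallback that changes the approach:

1. **Step 4, denitrative aromatisation.** The risk is over‑oxidation to the 4‑nitropyrrole or oxidation at the electron‑rich indoles. Fallback: drop the nitro dipolarophile and build the pyrrole from the enone (E)‑1‑(5‑benzyloxyindol‑3‑yl)‑3‑(2‑chloroindol‑3‑yl)propenone (N‑protected) by Michael addition of benzyl N‑(diphenylmethylene)glycinate, imine hydrolysis and cyclisation to the Δ1‑pyrroline, then DDQ dehydrogenation, so no nitro group has to be lost.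
2. **Step 5, hydrolysis of the 2‑chloroindole.** The risk is that the acid needed damages the indolyl‑pyrrole or cleaves the benzyl ester. Fallback: carry the oxygen from the start as a 2‑benzyloxyindole (SNAr of benzyl alkoxide on an N‑protected form of 1 before the Henry step), so the oxindole is revealed in the final hydrogenolysis and no acid step is needed.
3. **Step 3, cycloaddition with two free N–H indoles and a push–pull nitroalkene.** The risk is low reactivity or a stalled Michael adduct. Fallback: a Barton–Zard pyrrole synthesis from nitroalkene 3 and benzyl isocyanoacetate to give benzyl 3‑(2‑chloroindol‑3‑yl)pyrrole‑2‑carboxylate, followed by C5‑selective bromination and Suzuki coupling with an N‑Boc‑5‑benzyloxyindol‑3‑yl boronate.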